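## Analysis of the target

The target is a macrocyclic bis(bibenzyl), C28H24O4. Four benzene rings are joined into one 18-membered ring by two CH2–CH2 bridges (ring A to ring B, ring C to ring D) and two diaryl ether oxygens (ring B to ring C, ring D to ring A). Ring A carries the ether oxygen to ring D on C-1, the bridge to ring B on C-2 and a free hydroxyl on C-4. Ring B is para-linked and ring D is meta-linked. Ring C carries the ether oxygen to ring B on C-1, a free hydroxyl on the adjacent C-2 and the bridge to ring D on C-5. There is no stereocentre. Both phenols sit on electron-rich rings (a hydroquinone monoaryl ether in ring A, a catechol monoaryl ether in ring C) and are best unveiled late. The difficulty lies in closing an 18-membered ring that contains a para-bridged arene, in making two unsymmetrical diaryl ethers, one of them at an electron-rich carbon of ring A, and in keeping four oxygen functions apart. The strategy rests on ring A: the hydroxyl carbon C-4 is para to the ether carbon C-1, so a nitro group at C-4 can activate a C-1 fluoride towards a phenoxide and can afterwards be converted into that hydroxyl.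

## Retrosynthetic reasoning

**Ring C hydroxyl.** The O–CH3 bond at C-2 of ring C is cut last, leading from 21 back to the monomethyl ether 20. A methyl ether survives every earlier step, and it keeps ring C from offering a second nucleophile in the ring closure.

**Ring A hydroxyl.** The C-4 oxygen of ring A in 20 is traced back through the diazonium salt 19 and the amine 18 to the nitro group of macrocycle 17. The forward sequence is nitro reduction, diazotisation and hydroxylation, on a macrocycle that by then has no other reducible or nucleophilic group.

**Macrocycle.** The ring of 17 is opened at the bond between the ring D oxygen and C-1 of ring A, giving the seco fluoronitroarene 16. This bond is chosen because C-1 is the only ether carbon of the target that lies para to a position where a strong acceptor can be placed without adding a carbon. The forward reaction must favour closure of the 18-membered ring over intermolecular ether formation. Because 16 has one free phenol and one activated C–F bond, the connectivity of the product is not in doubt.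

**Ring D phenol.** The phenol of 16 is traced back to the isopropyl ether 15. An isopropyl ether is inert to base, hydride, ylides and hydrogenation, and a Lewis acid removes it more readily than the ring C methyl ether.

**Ring A–ring B bridge.** The CH2–CH2 bridge of 15 is traced back to the stilbene 14, and its C=C bond is cut to the ylide 13 (from phosphonium salt 11) and the aldehyde 12. The ylide is placed on the ring B fragment and the aldehyde on ring A so that no carbanion is ever generated on a molecule that also holds the activated C–F bond. The saturation step has to leave the nitro group and the fluoride untouched.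

**Ring B–ring C ether.** Salt 11 comes from alcohol 10 and this from aldehyde 9. The ether of 9 is cut at the ring B carbon, giving phenol 7 and aldehyde 8, whose formyl group activates its own fluoride and then serves as the handle for the bridge.

**Ring C–ring D bridge.** Phenol 7 comes from stilbene 6 by one hydrogenation that saturates the alkene and removes the benzyl group. Stilbene 6 is cut at its C=C bond to the ylide 5 (from salt 3) and aldehyde 4. Salt 3 comes from alcohol 2, and 2 from the purchased diol 1 by alkylation of its phenol alone.

## Alternatives that were turned down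

**Alternative 1:** Ring A is built rather than bought, by cutting three of its C–C bonds.
- **Key step:** A Dötz benzannulation of the terminal alkyne A2 (which already carries rings B, C and D and a bromine on ring D) with the chromium carbene complex A3 would give the hydroquinone monomethyl ether A1.
- **For:** Alkyne insertion places the large substituent ortho to the new hydroxyl, as ring A needs. The C-4 oxygen arrives as a methyl ether, so no nitro group has to be exchanged for a hydroxyl. On this point it is stronger than the chosen route, which spends three steps and a diazonium salt there.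
- **Against:** The benzannulation does not close the macrocycle. A1 would still have to be cyclised by an Ullmann etherification between an ortho-alkylated phenol and an unactivated aryl bromide, a hot and slow copper-mediated reaction that suits high dilution poorly. It also needs stoichiometric chromium, a separate preparation of A3, a two-carbon homologation to reach the butynyl chain of A2, and loss of the silyl group.
- **Comparison:** The chosen strategy gives up the direct oxygenation. In return it closes the ring with an activated electrophile at moderate temperature and builds ring A from a purchased arene, so the risk sits in one step and not two.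

**Alternative 2:** The ring is opened at the ether between ring B and ring C.
- **Key step:** The seco diphenol A5 has the ring D–O–ring A ether and both bridges in place, with two chlorines flanking the ring B phenol and two bromines flanking the ring C phenol. Tl(NO3)3 in methanol would oxidise ring C, the ring B oxygen would add at a bromine-bearing ortho carbon, and zinc in acetic acid would reduce the bromodienone to macrocycle A4.
- **For:** The closure runs at low temperature and needs no activated fluoride. Ring A keeps a methyl ether throughout, so there is no diazonium chemistry; here it is as strong as or stronger than the chosen route. The ring C hydroxyl emerges free.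
- **Against:** Four halogens are introduced only to steer the oxidation, and three must be removed after A4, before a demethylation. The oxidant is stoichiometric and toxic. It must distinguish two halophenols by a small difference between bromine and chlorine. Ring A of A5 is a para-dioxygenated arene that trivalent thallium in methanol could itself dearomatise.
- **Comparison:** The chosen route fixes the roles of nucleophile and electrophile by construction and forms the closing bond by a two-electron addition–elimination that tolerates every group present. Its nitro-to-hydroxyl exchange costs about what the halogenation and dehalogenation cost here.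

**Alternative 3:** Both CH2–CH2 bonds are cut at once.
- **Key step:** Each bridge is replaced by a CH2–S–CH2 link in the 20-membered dithia macrocycle A7. Irradiation in P(OMe)3 would extrude both sulfur atoms and contract the ring to the di-O-methyl ether A6.
- **For:** Thioether formation from benzylic thiolates and bromides is among the most forgiving macrocyclisations. Both diaryl ethers are made beforehand between separate molecules. A6 is one global demethylation from the target, with no nitro group and no diazonium salt, so the end-game is simpler than in the chosen route.
- **Against:** A7 is unsymmetrical. Joining a bis(bromomethyl) half to a bis(mercaptomethyl) half can close in two orientations, giving A7 and a constitutional isomer with the bridges interchanged, unless the four benzylic positions are differentiated and joined stepwise at a cost in steps. Each extrusion passes through a benzylic radical pair that can recombine at a ring carbon or escape, and two must succeed in one molecule. Dilute UV photolysis scales poorly. The ring D–O–ring A ether would have to be made without nitro activation.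
- **Comparison:** The chosen route forms each bridge by a Wittig reaction and hydrogenation with defined connectivity and keeps all steps thermal. It pays with a longer linear sequence and the three-step end-game.

Key step: step 11

Assumption: the 18-membered ring is taken to be conformationally mobile at ambient temperature, so the target is achiral and no atropisomer needs control; 3-(benzyloxy)-4-methoxybenzaldehyde, the benzyl ether of isovanillin, is used as a purchased starting material.

## Route

Step 1
Reactants: 1 3-hydroxybenzyl alcohol
Product: 2 [3-(propan-2-yloxy)phenyl]methanol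
Conditions: 2-bromopropane, K2CO3, DMF, 60 °C
Reagents that add atoms: 2-bromopropane, CC(C)Br
Why: Williamson ether synthesis; the carbonate deprotonates only the phenol, which is far more acidic than the benzylic alcohol, so alkylation should be confined to the ring D oxygen.

Step 2
Reactants: 2 [3-(propan-2-yloxy)phenyl]methanol
Product: 3 triphenyl[3-(propan-2-yloxy)benzyl]phosphonium bromide
Conditions: PPh3·HBr, MeCN, reflux
Reagents that add atoms: triphenylphosphine hydrobromide, [Br-].c1ccc(cc1)[PH+](c1ccccc1)c1ccccc1
Why: Direct conversion of a benzylic alcohol into its phosphonium salt: the protonated alcohol is displaced by bromide and the benzylic bromide is quaternised by the phosphine in the same flask; the aryl isopropyl ether is stable to this weak acid.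

Step 3
Reactants: 3 triphenyl[3-(propan-2-yloxy)benzyl]phosphonium bromide; 4 3-(benzyloxy)-4-methoxybenzaldehyde
Product: 6 2-(benzyloxy)-1-methoxy-4-{2-[3-(propan-2-yloxy)phenyl]ethenyl}benzene (E/Z mixture), via phosphorus ylide 5 (not isolated)
Conditions: KOtBu, THF, 0 °C; then 4, 0 °C to rt
Reagents that add atoms: none
Why: Wittig olefination of a non-enolisable aldehyde with a semi-stabilised benzylic ylide; the alkene geometry is irrelevant because the double bond is saturated in the next step.

Step 4
Reactants: 6 2-(benzyloxy)-1-methoxy-4-{2-[3-(propan-2-yloxy)phenyl]ethenyl}benzene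
Product: 7 2-methoxy-5-{2-[3-(propan-2-yloxy)phenyl]ethyl}phenol
Conditions: H2 (1 atm), Pd/C, EtOAc/EtOH, rt
Reagents that add atoms: none
Why: Heterogeneous hydrogenation saturates both alkene isomers and hydrogenolyses the benzyl ether in one operation, freeing only the ring C phenol; the isopropyl and methyl ethers are inert.

Step 5
Reactants: 7 2-methoxy-5-{2-[3-(propan-2-yloxy)phenyl]ethyl}phenol; 8 4-fluorobenzaldehyde
Product: 9 4-(2-methoxy-5-{2-[3-(propan-2-yloxy)phenyl]ethyl}phenoxy)benzaldehyde
Conditions: K2CO3, DMF, 140 °C
Reagents that add atoms: none
Why: Intermolecular SNAr; the para formyl group stabilises the Meisenheimer adduct, and 7 has a single free phenol, so only the ring B–O–ring C ether can form.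

Step 6
Reactants: 9 4-(2-methoxy-5-{2-[3-(propan-2-yloxy)phenyl]ethyl}phenoxy)benzaldehyde
Product: 10 [4-(2-methoxy-5-{2-[3-(propan-2-yloxy)phenyl]ethyl}phenoxy)phenyl]methanol
Conditions: NaBH4, THF/MeOH, 0 °C
Reagents that add atoms: none
Why: Borohydride reduction of an aromatic aldehyde; no other reducible group is present.

Step 7
Reactants: 10 [4-(2-methoxy-5-{2-[3-(propan-2-yloxy)phenyl]ethyl}phenoxy)phenyl]methanol
Product: 11 [4-(2-methoxy-5-{2-[3-(propan-2-yloxy)phenyl]ethyl}phenoxy)benzyl]triphenylphosphonium bromide
Conditions: PPh3·HBr, MeCN, reflux
Reagents that add atoms: triphenylphosphine hydrobromide, [Br-].c1ccc(cc1)[PH+](c1ccccc1)c1ccccc1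
Why: Same alcohol-to-phosphonium conversion as in step 2; the para aryloxy group makes the benzylic position ionise easily, and the phosphine in stoichiometric amount should trap it before any Friedel–Crafts alkylation.

Step 8
Reactants: 11 [4-(2-methoxy-5-{2-[3-(propan-2-yloxy)phenyl]ethyl}phenoxy)benzyl]triphenylphosphonium bromide; 12 2-fluoro-5-nitrobenzaldehyde
Product: 14 1-fluoro-2-[2-(4-{2-methoxy-5-[2-(3-(propan-2-yloxy)phenyl)ethyl]phenoxy}phenyl)ethenyl]-4-nitrobenzene (E/Z mixture), via phosphorus ylide 13 (not isolated)
Conditions: NaN(SiMe3)2 (slightly under 1 equiv), THF, −78 to 0 °C; then 12, −78 °C to rt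
Reagents that add atoms: none
Why: Wittig olefination with a pre-formed ylide; the hindered amide base is fully consumed before the aldehyde is added, so no nucleophilic base meets the activated C–F bond, and addition of the ylide to the strongly electrophilic formyl group at −78 °C should outrun attack at the arene.

Step 9
Reactants: 14 1-fluoro-2-[2-(4-{2-methoxy-5-[2-(3-(propan-2-yloxy)phenyl)ethyl]phenoxy}phenyl)ethenyl]-4-nitrobenzene
Product: 15 1-fluoro-2-[2-(4-{2-methoxy-5-[2-(3-(propan-2-yloxy)phenyl)ethyl]phenoxy}phenyl)ethyl]-4-nitrobenzene
Conditions: H2 (4 bar), RhCl(PPh3)3 (cat.), THF/t-BuOH (1:1), 40 °C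
Reagents that add atoms: none
Why: Homogeneous hydrogenation with RhCl(PPh3)3 reduces the disubstituted alkene through the usual dihydride–alkene insertion cycle while sparing aromatic nitro groups and aryl fluorides; the medium is neutral and free of nucleophiles, so the activated fluoride should survive.

Step 10
Reactants: 15 1-fluoro-2-[2-(4-{2-methoxy-5-[2-(3-(propan-2-yloxy)phenyl)ethyl]phenoxy}phenyl)ethyl]-4-nitrobenzene
Product: 16 3-{2-[3-(4-[2-(2-fluoro-5-nitrophenyl)ethyl]phenoxy)-4-methoxyphenyl]ethyl}phenol
Conditions: BCl3, CH2Cl2, −78 to 0 °C; then H2O
Reagents that add atoms: none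
Why: Lewis-acid dealkylation of an aryl isopropyl ether; chloride attacks the secondary carbon, which ionises far more readily than a methyl group, so the ring C methyl ether, both diaryl ethers, the nitro group and the fluoride should remain.

Step 11
Reactants: 16 3-{2-[3-(4-[2-(2-fluoro-5-nitrophenyl)ethyl]phenoxy)-4-methoxyphenyl]ethyl}phenol
Product: 17 nitro macrocycle (the ring C methyl ether of the target with NO2 in place of the ring A hydroxyl)
Conditions: Cs2CO3, DMF, 80 °C, slow addition of 16 by syringe pump, final concentration about 0.003 M
Reagents that add atoms: none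
Why: Cs2CO3 deprotonates the ring D phenol of 16, and the phenoxide adds to C-1 of ring A, the fluorine-bearing carbon, giving a Meisenheimer adduct whose charge is delocalised into the para nitro group at C-4; loss of fluoride then forms the O–C(ring A) bond. The closest known reaction type is the intramolecular SNAr macrocyclisation of a phenoxide onto a nitro-activated aryl fluoride, an established way to close macrocyclic diaryl ethers. The one ring formed is the 18-membered macrocycle, closed end to end by attack of the tethered oxygen on the arene carbon, with both ethylene bridges and the ring B–O–ring C ether already in place. No stereocentre is created. The selectivity needed is ring closure over intermolecular ether formation; slow addition into a dilute suspension of the base keeps the standing concentration of phenoxide very low, and displacement para to nitro in DMF should be fast enough to consume each molecule before it meets another. Site selectivity is not in question, because 16 has one free phenol and one activated C–F bond, the ring C oxygen being capped as its methyl ether. The ethylene chain at C-2 of ring A slows the addition somewhat, but it is the tether itself and so delivers the nucleophile to this carbon.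

Step 12
Reactants: 17 nitro macrocycle
Product: 18 amino macrocycle (as 17 with NH2 in place of NO2)
Conditions: H2 (1 atm), Pd/C, EtOAc/MeOH, rt
Reagents that add atoms: none
Why: Catalytic hydrogenation of an aromatic nitro group; at this stage the molecule holds no benzyl ether, halogen or alkene, and diaryl ethers are stable.

Step 13
Reactants: 18 amino macrocycle
Product: 20 hydroxy macrocycle (the ring C methyl ether of the target), via arenediazonium hydrogensulfate 19 (not isolated)
Conditions: NaNO2, aq. H2SO4/AcOH, 0 °C; then Cu(NO3)2 (large excess), Cu2O (substoichiometric), H2O, rt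
Reagents that add atoms: water, O (oxygen of the new hydroxyl); sodium nitrite, [Na+].[O-]N=O (second nitrogen of 19 only); sulfuric acid, OS(=O)(=O)O (counter-ion of 19 only)
Why: Diazotisation followed by a Sandmeyer-type hydroxylation: monovalent copper reduces the diazonium ion to the aryl radical with loss of N2, and hydrated divalent copper captures the radical and delivers the phenol at room temperature, which avoids the boiling acid in which an aryl cation could attack the neighbouring electron-rich rings.

Step 14
Reactants: 20 hydroxy macrocycle
Product: 21 target, CNP0135015.0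
Conditions: BBr3, CH2Cl2, −78 °C to rt; then H2O
Reagents that add atoms: none
Why: Lewis-acid cleavage of the aryl methyl ether by bromide attack on the methyl group of the boron-complexed ether; diaryl ethers are not cleaved under these conditions.

## Compound list

1 | 3-hydroxybenzyl alcohol | OCc1cccc(O)c1 | starting material
2 | [3-(propan-2-yloxy)phenyl]methanol | CC(C)Oc1cccc(CO)c1 | intermediate
3 | triphenyl[3-(propan-2-yloxy)benzyl]phosphonium bromide | CC(C)Oc1cccc(C[P+](c2ccccc2)(c2ccccc2)c2ccccc2)c1.[Br-] | intermediate
4 | 3-(benzyloxy)-4-methoxybenzaldehyde | COc1ccc(C=O)cc1OCc1ccccc1 | starting material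
5 | triphenyl{[3-(propan-2-yloxy)phenyl]methylidene}phosphorane (ylide of 3, not isolated) | CC(C)Oc1cccc(C=P(c2ccccc2)(c2ccccc2)c2ccccc2)c1 | intermediate
6 | 2-(benzyloxy)-1-methoxy-4-{2-[3-(propan-2-yloxy)phenyl]ethenyl}benzene (E/Z mixture) | COc1ccc(C=Cc2cccc(OC(C)C)c2)cc1OCc1ccccc1 | intermediate
7 | 2-methoxy-5-{2-[3-(propan-2-yloxy)phenyl]ethyl}phenol | COc1ccc(CCc2cccc(OC(C)C)c2)cc1O | intermediate
8 | 4-fluorobenzaldehyde | O=Cc1ccc(F)cc1 | starting material
9 | 4-(2-methoxy-5-{2-[3-(propan-2-yloxy)phenyl]ethyl}phenoxy)benzaldehyde | COc1ccc(CCc2cccc(OC(C)C)c2)cc1Oc1ccc(C=O)cc1 | intermediate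
10 | [4-(2-methoxy-5-{2-[3-(propan-2-yloxy)phenyl]ethyl}phenoxy)phenyl]methanol | COc1ccc(CCc2cccc(OC(C)C)c2)cc1Oc1ccc(CO)cc1 | intermediate
11 | [4-(2-methoxy-5-{2-[3-(propan-2-yloxy)phenyl]ethyl}phenoxy)benzyl]triphenylphosphonium bromide | COc1ccc(CCc2cccc(OC(C)C)c2)cc1Oc1ccc(C[P+](c2ccccc2)(c2ccccc2)c2ccccc2)cc1.[Br-] | intermediate
12 | 2-fluoro-5-nitrobenzaldehyde | O=Cc1cc([N+](=O)[O-])ccc1F | starting material
13 | ylide of 11 (not isolated) | COc1ccc(CCc2cccc(OC(C)C)c2)cc1Oc1ccc(C=P(c2ccccc2)(c2ccccc2)c2ccccc2)cc1 | intermediate
14 | 1-fluoro-2-[2-(4-{2-methoxy-5-[2-(3-(propan-2-yloxy)phenyl)ethyl]phenoxy}phenyl)ethenyl]-4-nitrobenzene (E/Z mixture) | COc1ccc(CCc2cccc(OC(C)C)c2)cc1Oc1ccc(C=Cc2cc([N+](=O)[O-])ccc2F)cc1 | intermediate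
15 | 1-fluoro-2-[2-(4-{2-methoxy-5-[2-(3-(propan-2-yloxy)phenyl)ethyl]phenoxy}phenyl)ethyl]-4-nitrobenzene | COc1ccc(CCc2cccc(OC(C)C)c2)cc1Oc1ccc(CCc2cc([N+](=O)[O-])ccc2F)cc1 | intermediate
16 | 3-{2-[3-(4-[2-(2-fluoro-5-nitrophenyl)ethyl]phenoxy)-4-methoxyphenyl]ethyl}phenol (seco precursor) | O=[N+]([O-])c1ccc(F)c(CCc2ccc(Oc3cc(CCc4cccc(O)c4)ccc3OC)cc2)c1 | intermediate
17 | nitro macrocycle (ring A NO2 at C-4, ring C OMe) | O=[N+]([O-])c1ccc2c(c1)CCc1ccc(cc1)Oc1cc(ccc1OC)CCc1cccc(c1)O2 | intermediate
18 | amino macrocycle (ring A NH2 at C-4, ring C OMe) | Nc1ccc2c(c1)CCc1ccc(cc1)Oc1cc(ccc1OC)CCc1cccc(c1)O2 | intermediate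
19 | arenediazonium hydrogensulfate of 18 (not isolated) | N#[N+]c1ccc2c(c1)CCc1ccc(cc1)Oc1cc(ccc1OC)CCc1cccc(c1)O2.OS(=O)(=O)[O-] | intermediate
20 | hydroxy macrocycle (ring A OH at C-4, ring C OMe) | Oc1ccc2c(c1)CCc1ccc(cc1)Oc1cc(ccc1OC)CCc1cccc(c1)O2 | intermediate
21 | CNP0135015.0 | Oc1ccc2c(c1)CCc1ccc(cc1)Oc1cc(ccc1O)CCc1cccc(c1)O2 | target

## Step count and least certain steps

Total step count: 14. Longest linear sequence: 14 steps, from 1 to 21; compounds 4, 8 and 12 enter as purchased materials.

**Step 11 (key step).** Intermolecular ether formation may compete with ring closure if the para-bridged ring B holds the two ends apart in the transition state, and traces of water may hydrolyse the activated fluoride at 80 °C.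
Fallback: the ring would be closed at the ring A–ring B bridge by an intramolecular Wittig reaction, with the ring D–O–ring A ether made beforehand between separate molecules. It sets out from aldehyde 9.
- BCl3 in CH2Cl2 removes the isopropyl group to give 4-{5-[2-(3-hydroxyphenyl)ethyl]-2-methoxyphenoxy}benzaldehyde F1.
- Its phenoxide (K2CO3, DMF, 80 °C) displaces the fluoride of purchased (2-fluoro-5-nitrophenyl)methanol (OCc1cc([N+](=O)[O-])ccc1F) to give the hydroxymethyl diaryl ether F2.
- PPh3·HBr in MeCN converts the benzylic alcohol into the phosphonium bromide F3.
- NaOMe in CH2Cl2/MeOH under high dilution forms the ylide F4, which closes onto the ring B aldehyde to give the macrocyclic nitrostilbene F5 as an E/Z mixture.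
- Hydrogenation over Pd/C reduces the alkene and the nitro group together, and the route is rejoined at amine 18.

**Step 13.** The diazonium group may be lost by paths other than hydroxylation: hydrogen abstraction by the aryl radical, azo coupling onto the electron-rich rings C and D, or nitrosation of those rings by excess nitrous acid.
Fallback: the C–O bond would be made by cross-coupling. It sets out from amine 18.
- Diazotisation as before and treatment with KI gives the aryl iodide F6 (ring A iodide, ring C methyl ether).
- Palladium-catalysed hydroxylation (Pd2(dba)3, tBuXPhos, KOH, dioxane/H2O, 100 °C), through oxidative addition to zerovalent palladium and C–O reductive elimination, gives phenol 20.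

**Step 9.** Hydrogenation of the E isomer of 14 may stall, since 1,2-diarylethenes bind RhCl(PPh3)3 poorly, and forcing conditions may begin to reduce the nitro group.
Fallback: the alkene would be carried through the ring closure and reduced together with the nitro group. It sets out from stilbene 14.
- BCl3 gives the stilbene phenol F7.
- Cs2CO3 in DMF under high dilution closes it to the macrocyclic nitrostilbene F5; the Z-rich mixture expected from the salt-poor Wittig conditions is the isomer better disposed to close.
- Hydrogenation over Pd/C gives amine 18.

**Step 8.** The ylide or residual base may attack the doubly activated C–F bond of aldehyde 12 instead of its formyl group, consuming both partners.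
Fallback: the bridge would be made by a B-alkyl Suzuki coupling, which needs neither the ylide nor an alkene reduction next to the nitro group. It sets out from aldehyde 9.
- Methylenation with methylidenetriphenylphosphorane (from methyltriphenylphosphonium bromide and KOtBu, THF) gives the styrene F8.
- Hydroboration with 9-borabicyclo[3.3.1]nonane in THF gives the primary alkylborane F9, used in solution.
- Coupling with purchased 2-bromo-1-fluoro-4-nitrobenzene (O=[N+]([O-])c1ccc(F)c(Br)c1; PdCl2(dppf), K3PO4, DMF/THF, 50 °C) gives 15.

## Further compounds

F1 | step 11 | 4-{5-[2-(3-hydroxyphenyl)ethyl]-2-methoxyphenoxy}benzaldehyde | COc1ccc(CCc2cccc(O)c2)cc1Oc1ccc(C=O)cc1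
F2 | step 11 | 4-[5-(2-{3-[2-(hydroxymethyl)-4-nitrophenoxy]phenyl}ethyl)-2-methoxyphenoxy]benzaldehyde | COc1ccc(CCc2cccc(Oc3ccc([N+](=O)[O-])cc3CO)c2)cc1Oc1ccc(C=O)cc1
F3 | step 11 | {2-[3-(2-{3-(4-formylphenoxy)-4-methoxyphenyl}ethyl)phenoxy]-5-nitrobenzyl}triphenylphosphonium bromide | COc1ccc(CCc2cccc(Oc3ccc([N+](=O)[O-])cc3C[P+](c3ccccc3)(c3ccccc3)c3ccccc3)c2)cc1Oc1ccc(C=O)cc1.[Br-]
F4 | step 11 | ylide of F3 | COc1ccc(CCc2cccc(Oc3ccc([N+](=O)[O-])cc3C=P(c3ccccc3)(c3ccccc3)c3ccccc3)c2)cc1Oc1ccc(C=O)cc1
F5 | step 11 | macrocyclic nitrostilbene (17 with CH=CH between ring A and ring B, E/Z mixture) | O=[N+]([O-])c1ccc2c(c1)C=Cc1ccc(cc1)Oc1cc(ccc1OC)CCc1cccc(c1)O2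
F6 | step 13 | iodo macrocycle (18 with I in place of NH2) | Ic1ccc2c(c1)CCc1ccc(cc1)Oc1cc(ccc1OC)CCc1cccc(c1)O2
F7 | step 9 | 3-{2-[3-(4-[2-(2-fluoro-5-nitrophenyl)ethenyl]phenoxy)-4-methoxyphenyl]ethyl}phenol (E/Z mixture) | COc1ccc(CCc2cccc(O)c2)cc1Oc1ccc(C=Cc2cc([N+](=O)[O-])ccc2F)cc1
F8 | step 8 | 1-ethenyl-4-(2-methoxy-5-{2-[3-(propan-2-yloxy)phenyl]ethyl}phenoxy)benzene | COc1ccc(CCc2cccc(OC(C)C)c2)cc1Oc1ccc(C=C)cc1
F9 | step 8 | 9-{2-[4-(2-methoxy-5-{2-[3-(propan-2-yloxy)phenyl]ethyl}phenoxy)phenyl]ethyl}-9-borabicyclo[3.3.1]nonane | COc1ccc(CCc2cccc(OC(C)C)c2)cc1Oc1ccc(CCB2C3CCCC2CCC3)cc1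
A1 | alternative 1 | open-chain ring A phenol with ring D bromide | COc1ccc(O)c(CCc2ccc(Oc3cc(CCc4cccc(Br)c4)ccc3OC)cc2)c1
A2 | alternative 1 | terminal alkyne carrying rings B, C and D | C#CCCc1ccc(Oc2cc(CCc3cccc(Br)c3)ccc2OC)cc1
A3 | alternative 1 | pentacarbonyl{methoxy[(E)-2-(trimethylsilyl)ethenyl]carbene}chromium | COC(/C=C/[Si](C)(C)C)=[Cr](=C=O)(=C=O)(=C=O)(=C=O)=C=O
A4 | alternative 2 | dichloro bromo macrocycle with free ring C hydroxyl | COc1ccc2c(c1)CCc1cc(Cl)c(c(Cl)c1)Oc1cc(cc(Br)c1O)CCc1cccc(c1)O2
A5 | alternative 2 | seco dichloro dibromo diphenol | COc1ccc(Oc2cccc(CCc3cc(Br)c(O)c(Br)c3)c2)c(CCc2cc(Cl)c(O)c(Cl)c2)c1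
A6 | alternative 3 | di-O-methyl ether of the target | COc1ccc2c(c1)CCc1ccc(cc1)Oc1cc(ccc1OC)CCc1cccc(c1)O2
A7 | alternative 3 | 20-membered dithia macrocycle | COc1ccc2c(c1)CSCc1ccc(cc1)Oc1cc(ccc1OC)CSCc1cccc(c1)O2
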